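I decide to treat the exchange between isomer and starting material as a first-order lag: during and just after the feed, isomer chases starting material, and afterwards it follows it down. The question is where the chase ends.

common to all: starting material 10 mM (fed, over 2.5 min)
- ochre: catalyst 2 mol%; the very flask that is asked about, followed so far
- grey: catalyst 1.3 mol%; run made earlier
- flask: catalyst 2 mol%; time 2.5 h

- ochre (time / min: isomer of the product / %, target / %): 1.33: 1.3, 3.3; 2.50: 5.4, 4.8; 5.00: 9.5, 12.9; 10.0: 6.7, 17.8; 15.0: 5.7, 21.2; 30.0: 7.1, 22.8
- grey (time / min: isomer of the product / %, target / %): 1.33: 1.2, 1.0; 3.00: 7.8, 4.6; 6.00: 9.8, 8.1; 15.0: 7.0, 17.6; 30.0: 6.8, 23.2; 60.0: 4.6, 19.8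

(standard deviation of a reading: 1 percentage point)

1. time up to 2.5 h at which isomer of the product stands highest
2. the amount of isomer of the product, in percent of the starting material charged, at that time

No run reads starting material, so I use the rest, meaning whatever is neither target nor isomer. That is starting material plus uncatalysed product.

| run | time | rest | isomer / rest |
|---|---|---|---|
| ochre | 2.50 min | 89.8 % | 0.0601 |
| grey | 3.00 min | 87.6 % | 0.0890 |
| ochre | 5.00 min | 77.6 % | 0.122 |
| grey | 6.00 min | 82.1 % | 0.119 |
| ochre | 10.0 min | 75.5 % | 0.0887 |
| grey | 15.0 min | 75.4 % | 0.0928 |

The first two rows show the lag still filling. The middle two, read at different times and catalyst loadings, agree within the scatter, so I take their mean as the standing ratio (a quasi-equilibrium) and, assuming that little of the rest is uncatalysed product so early, as c(isomer)/c(starting material) = 0.121, a reading with scatter. In the last two rows the ratio stands lower than in the middle two, and, with the scatter of each reading in mind, I tentatively read that as uncatalysed product growing inside the rest. My reckoning puts the top between 5.00 min and 6.00 min, with isomer then tracking this ratio.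

The forecast says 4.8 min and 9.3 %: “It should peak soon after dosing ends”. Its time lies just before my window.

The flask tops at 5.92 min with 8.40 %, later than the forecast's time.

    starting material → uncatalysed product (k = 2.00 × 10⁻⁴ s⁻¹)
    starting material + catalyst ⇌ target + catalyst, rate k2*[starting material]*[catalyst] forward; the back reaction follows from the equilibrium constant (K = 0.460, k = 3.00 L mol⁻¹ s⁻¹)
    target + catalyst ⇌ isomer of the product + catalyst, rate k3*[catalyst]*[target] forward; the back reaction follows from the equilibrium constant (K = 0.270, k = 2.10 L mol⁻¹ s⁻¹)
    isomer of the product ⇌ starting material (k = 0.0100 s⁻¹)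

At the end of the feed the flask holds 89.2 % starting material and 5.22 % isomer, the exchange has a relaxation half-life of 1.03 min, and at the top the flask holds 73.6 % starting material and 8.40 % isomer; after the top, isomer falls together with starting material. At 1.25 h the ratio times 34.8 % starting material gives 4.21 % against 4.41 % isomer in the flask. In the neighbouring flask read at 40 min, it gives 5.46 % from 45.1 % starting material, and that flask holds 5.72 % isomer.

(The runs stem from a simulated flask for an exercise; the scatter is artificial.)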